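Assumptions: (S)-(+)-terpinen-4-ol is bought in an enantiopure grade. Daucane numbering is used: C1 = quaternary C–Me, C4 = C(OH)(i-Pr), C5 = ring-fusion CH, C6 = ester carbinol, C8=C9 = alkene. α is the face carrying i-Pr and H-5. β is the face carrying 4-OH and 1-Me.

## Retrosynthetic overview
1. Ferutinine ⇒ jaeschkeanadiol, by aroylation of the secondary O6 only (the tertiary 4-OH is inert).
2. The seven-membered ring is closed last: C8=C9 by ring-closing metathesis, and C6–C7 (with the C6 carbinol) by chelate-controlled methallyl addition to a C6 aldehyde.
3. Key disconnection is C1–C10: a light-driven conjugate allylation of a cyclopentene carbaldehyde sets quaternary C1. C5 is then set by equilibration.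
4. The five-membered ring is made first, by ozonolysis/aldol ring contraction of (S)-terpinen-4-ol. This starting material supplies C4 with its OH and i-Pr, and C4 controls C1, C5 and C6.

## Route

**Step 1**
Reactants: 1, (S)-(+)-terpinen-4-ol
Product: 2, (S)-3-hydroxy-6-oxo-3-(propan-2-yl)heptanal (partly present as its five-membered hemiketal)
Conditions: O3, CH2Cl2, −78 °C; then Me2S, −78 °C → rt
Reagents that add atoms: ozone, [O-][O+]=O
Why: Criegee ozonolysis cleaves the only C=C, and the carbinol stereocentre is not involved.

**Step 2**
Reactants: 2
Product: 3, (R)-5-hydroxy-2-methyl-5-(propan-2-yl)cyclopent-1-ene-1-carbaldehyde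
Conditions: Bn2NH·TFA (20 mol %), toluene, 4 Å MS, 40 °C
Reagents that add atoms: none
Why: In this enamine-mediated 5-(enolexo) intramolecular aldol condensation the aldehyde enamine attacks the methyl ketone, as with limonene-type keto aldehydes; C4 is fully substituted and keeps its configuration.

**Step 3 (key step)**
Reactants: 3; 4, allyltributylstannane
Product: 5, (1R,2R,5R)-2-hydroxy-5-methyl-2-(propan-2-yl)-5-(prop-2-enyl)cyclopentane-1-carbaldehyde (allyl α, Me β, CHO β, H-5 α)
Conditions: Me3Al (1.05 equiv) + 2,6-diphenylphenol (2.1 equiv), toluene, rt; add 3, 0 °C → rt (−CH4); add 4 (3 equiv), CH2Cl2/toluene, 365 nm LED, −40 °C; 1 M HCl work-up; then Et3N (0.5 equiv), CH2Cl2, rt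
Reagents that add atoms: allyltributylstannane, C=CC[Sn](CCCC)(CCCC)CCCC
Why: Proposed new method: protonolysis of MeAl(OAr)2 by the 4-OH gives a substrate-bound O4–Al(OAr)2 that chelates the formyl oxygen in a six-membered ring; this red-shifts the π,π* band, makes the excited enal a stronger oxidant, and buries C6 and the whole β face under two very bulky achiral aryloxides; excitation triggers electron transfer from the stannane, Bu3Sn+ is lost, and the allyl radical couples with the persistent Al-bound oxyallyl radical at C1 from the only open (α) face, which avoids the reversible addition of a stabilised allyl radical to a tetrasubstituted acceptor and leaves the methyl cis to OH; hydrolysis followed by mild base equilibrates C5 so that CHO is trans to both i-Pr and allyl and hydrogen-bonded to the cis OH; the closest known reaction types are electron-transfer photoallylation of iminium salts and electron-poor alkenes by allyl-silanes/-stannanes, Lewis-acid chromophore activation of enones, and bulky aluminium aryloxide-directed 1,4-addition to enals.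

**Step 4**
Reactants: 5; 6, 2-methylallylmagnesium chloride
Product: 7, (1S)-1-[(1S,2R,5R)-2-hydroxy-5-methyl-2-(propan-2-yl)-5-(prop-2-enyl)cyclopentyl]-3-methylbut-3-en-1-ol
Conditions: 6 (2.5 equiv), THF/CH2Cl2, −78 °C; aq NH4Cl
Reagents that add atoms: 2-methylallylmagnesium chloride, CC(=C)C[Mg]Cl
Why: This is a Cram-chelate Grignard addition: the first equivalent forms the O4–Mg alkoxide, which chelates O6; the face on the C1 side is blocked by the β-methyl, so attack comes from the H-5 side and gives (6S).

**Step 5**
Reactants: 7
Product: 8, jaeschkeanadiol, (3R,3aS,4S,8aR)-6,8a-dimethyl-3-(propan-2-yl)-1,2,3,3a,4,5,8,8a-octahydroazulene-3,4-diol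
Conditions: Hoveyda–Grubbs II (5 mol %), 1,4-benzoquinone (10 mol %), toluene (3 mM), 80 °C (−C2H4)
Reagents that add atoms: none
Why: Ring-closing metathesis of the allyl and 1,1-disubstituted olefins gives the trisubstituted cycloheptene; no stereocentre is touched, the trans fusion is already fixed, and benzoquinone suppresses olefin migration.

**Step 6**
Reactants: 8; 9, 4-acetoxybenzoyl chloride
Product: 10, ferutinine
Conditions: 9 (1.5 equiv), DMAP, Et3N, CH2Cl2, 0 °C → rt; then MeOH, K2CO3, 0 °C, 20 min (one pot)
Reagents that add atoms: 4-acetoxybenzoyl chloride, CC(=O)Oc1ccc(C(=O)Cl)cc1 (the acetyl group is removed as MeOAc in the second operation)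
Why: DMAP-catalysed acylation reacts only at the secondary 6-OH with retention at C6, and the aryl acetate is methanolysed far faster than the hindered secondary benzoate.

## Compound list
1 | (S)-(+)-terpinen-4-ol | CC1=CC[C@](O)(C(C)C)CC1 | starting material
2 | (S)-3-hydroxy-6-oxo-3-(propan-2-yl)heptanal | CC(=O)CC[C@@](O)(C(C)C)CC=O | intermediate
3 | (R)-5-hydroxy-2-methyl-5-(propan-2-yl)cyclopent-1-ene-1-carbaldehyde | CC1=C(C=O)[C@](O)(C(C)C)CC1 | intermediate
4 | allyltributylstannane | C=CC[Sn](CCCC)(CCCC)CCCC | starting material
5 | (1R,2R,5R)-2-hydroxy-5-methyl-2-(propan-2-yl)-5-(prop-2-enyl)cyclopentane-1-carbaldehyde | C=CC[C@@]1(C)CC[C@@](O)(C(C)C)[C@@H]1C=O | intermediate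
6 | 2-methylallylmagnesium chloride | CC(=C)C[Mg]Cl | starting material
7 | allyl/methallyl diene-diol (6S) | C=CC[C@@]1(C)CC[C@@](O)(C(C)C)[C@@H]1[C@@H](O)CC(C)=C | intermediate
8 | jaeschkeanadiol | CC1=CC[C@@]2(C)CC[C@@](O)(C(C)C)[C@@H]2[C@@H](O)C1 | intermediate
9 | 4-acetoxybenzoyl chloride | CC(=O)Oc1ccc(C(=O)Cl)cc1 | starting material
10 | ferutinine | CC1=CC[C@@]2(C)CC[C@@](O)(C(C)C)[C@@H]2[C@@H](OC(=O)c2ccc(O)cc2)C1 | target

## Step count
Total steps: 6. Longest linear sequence: 6.

## Steps most likely to fail
1. **Step 3 (new photoallylation).**
   - Risks: competing [2+2] or Paternò–Büchi addition, 1,2-allylation, and weak α/β facial control.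
   - Fallback (known chemistry, pericyclic chirality transfer, +3 steps):
     - 1,2-addition of allylMgBr to 3, then DMP oxidation.
     - Evans–Saksena reduction with Me4NBH(OAc)3, where hydride delivered from the 4-OH face gives the (6S) carbinol.
     - Anionic oxy-Cope rearrangement (KH/18-crown-6). With H-6 held in the alkene plane by A(1,3) strain, the allyl unit sits on the α face and is transferred suprafacially to C1.
     - Base equilibration at C5 then gives 5.
2. **Step 2 (aldol condensation of a tertiary β-hydroxy aldehyde).**
   - Risks: amine-promoted dehydration or retro-aldol cleavage, and over-dehydration of 3 to a cyclopentadiene.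
   - Fallback (replaces enamine catalysis with a stepwise sequence):
     - TMSOTf/Et3N converts the aldehyde of 2 to its silyl enol ether and caps the OH.
     - BF3·OEt2-promoted intramolecular Mukaiyama aldol onto the ketone.
     - MsCl/Et3N elimination, then mild desilylation to 3.
3. **Step 4 (C6 configuration).**
   - Risk: non-chelated addition gives the 6-epimer.
   - Fallback: carry the epimer through the metathesis of step 5, then use it directly in a Mitsunobu esterification (PPh3, DIAD) with unprotected 4-hydroxybenzoic acid. The inversion gives 10 directly.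
   - Alternative: DMP oxidation to the C6 ketone followed by hydroxyl-directed Evans–Saksena reduction to 8.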